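Late in the north flask the target climbs slowly, and you have to say what another 40 h adds to it.

| flask | starting material | coupling partner | temperature | remark | time |
|---|---|---|---|---|---|
| north | 0.16 M | 2.5 equiv | 110 °C | the very flask that is asked about, followed so far |  |
| south | 0.11 M | 2.5 equiv | 95 °C | run made earlier |  |
| flask | 0.16 M | 2.50 equiv | 110 °C |  | 20 h |

| north: time / h | north: target / % | south: time / h | south: target / % |
|---|---|---|---|
| 4.00 | 5.8 | 2.00 | 2.2 |
| 8.00 | 10.6 | 4.00 | 0 |
| 12.0 | 10.2 | 8.00 | 0.8 |
| 15.0 | 11.3 | 15.0 | 6.1 |
| 20.0 | 12.0 | 30.0 | 10.2 |

(each reading ± 1 percentage point)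

- Monday's: at 20 h take out 90% of the target then present, then wait 40 h
- Friday's: at 20 h add coupling partner, 50.0% of the amount charged, then wait 40 h
- Wednesday's: change nothing and wait 40 h more
- Tuesday's: at 20 h raise the temperature by 20 K, then wait 40 h

* target, in percent of the starting material first charged, at 20 h
* which option adds most target ("none" when 2 percentage points or less is all one gets) (Monday's / Friday's / Wednesday's / Tuesday's / none)
* target present, with what was taken out counted in, in percent of the starting material first charged, after Monday's
* target present, with what was taken out counted in, in percent of the starting material first charged, after Wednesday's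

- what is taken out of target is counted as made
- additions bring no volume worth counting

My reckoning is this: gain equals the late creep, times the waiting time, times a multiplier for each option. Before taking any value, see which input has to be known well. A point wrong in the level at 20 h moves every total by that point and no gain. The scatter of the creep, taken over 40 h, is worth 5.3 percentage points, more than that single point, so the totals hang on the creep. The creep cancels when options are compared, so the ranking hangs on the multipliers.

The late creep, the fraction of the charge gained per hour, is the mean of the last two north readings minus the mean of the two before, over the hours between: 0.00167 h⁻¹. It puts the level at 20 h at 12.1% and Wednesday's total at 18.7%. I count Monday's as leaving the creep unchanged, so it gives the same total. Starting material is the limiting reagent, and if the creep follows the coupling partner as charged, Friday's takes it to 150% of what it was. The two runs read a like level of target, north at 8.00 h and south at 30.0 h, so their mean rates up to those readings, corrected for dilution, read a factor 2.68 for 15.0 K, or 0.428 of a power of ten. Tuesday's 20 K then multiplies the creep by 3.72, more than Friday's, for a gain of 25 points. I choose Tuesday's.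

The forecast differs, with 11.7% now, 20.5% after Monday's, 12% after Wednesday's and Monday's as best, on a ceiling “which suggests equilibrium (or product inhibition)”.

The flask gives 12.3% now, 18.1% after Monday's and 18.1% after Wednesday's. The gains are 5.8 points for Monday's, 5.8 points for Wednesday's, 7.7 points for Friday's and 13 points for Tuesday's, so Tuesday's is best.

    starting material + coupling partner → intermediate A (k = 0.00500 L mol⁻¹ min⁻¹, Ea = 72.0 kJ mol⁻¹)
    intermediate A → intermediate B (k = 0.00420 min⁻¹, Ea = 126 kJ mol⁻¹)
    starting material ⇌ intermediate C (K = 2.40, k = 0.00180 min⁻¹, Ea = 111 kJ mol⁻¹, ΔH = 60.0 kJ mol⁻¹)
    intermediate A → target (k = 0.00300 min⁻¹, Ea = 109 kJ mol⁻¹)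
    intermediate B ⇌ intermediate D (K = 11.0, k = 0.00320 min⁻¹, Ea = 121 kJ mol⁻¹, ΔH = −29.0 kJ mol⁻¹)
    starting material ⇌ dormant form (K = 12.0, k = 0.00440 min⁻¹, Ea = 116 kJ mol⁻¹, ΔH = −32.0 kJ mol⁻¹)
    (constants at 110 °C)

The neighbouring flask is the same recipe read at 30 h. The reckoned level plus the creep over the extra hours gives 13.8%, and that flask shows 13.9%.

(The numbers in the tables stem from a simulated flask for substances that don't exist, and the scatter is random.)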